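**Retrosynthetic overview**
1. Denticulatolide 25 comes from acetylation of 24. The 1,2-dioxane of 24 is built from H2O2 by two stereospecific C–O bond formations: perhydrolysis of a 7,8-epoxide at C8, then transannular 6-exo-tet displacement of an allylic chloride at C11. Both start from epoxy lactone 21.
2. Key disconnection: the whole α-methylene-γ-butyrolactone is removed as 2-bromoacrylic acid 18 by cutting O–C2 and C15–C1. This leaves the lactone-free C17 macrocyclic (1E,3E)-diene 17.
3. Enabling feature: the lactone carbinol carbon C2 lies between the ring-fusion carbon C1 and the trisubstituted C3=C4 alkene of the 14-membered ring. C1–C2–C3=C4 is therefore the 1,2-carbo-oxygenation pattern of a C1=C2–C3=C4 diene, reached through an η3-allylpalladium over C2–C4. The new lactone oxygen then deactivates C3=C4, so C7=C8 is the only alkene left open to epoxidation.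
4. 17 comes from CBS reduction and Nozaki–Hiyama–Kishi closure (C11–C12) of iodo aldehyde 14. 14 is assembled from farnesyl acetate (C2–C11, C18, C19), TMS-diazomethane (C1) and 2-butyn-1-ol (C12–C14, C20).
5. Ring order: 14-membered carbocycle (step 10), γ-lactone (step 13), temporary oxirane (step 14), 1,2-dioxane (step 17).

Key step: step 13

Remark on the chemistry: cembrane numbering is used (C1 ring-fusion CH, C2 lactone O–CH, C3=C4, C7 acetoxy carbon, C8 and C11 peroxide carbons, C12=C13, C15 α-carbon, C16 C=O, C17 exocyclic CH2, C18/C19/C20 methyls on C4/C8/C12). For step 13 it is assumed that (R)-SEGPHOS selects the Re face of C1; the antipode is equally accessible.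

**Step 1**
Reactants: 1 (2E,6E)-farnesyl acetate
Product: 2 10-bromo-11-hydroxy-10,11-dihydrofarnesyl acetate (racemic at CHBr)
Conditions: NBS, THF–H2O, 0 °C
Reagents that add atoms: N-bromosuccinimide O=C1CCC(=O)N1Br; water O
Why: Electrophilic bromohydrin formation in aqueous THF is known to pick the terminal isopropylidene alkene of farnesyl esters (the internal alkene is more shielded, C3=C4 is deactivated by the allylic acetate), water opens the bromonium ion at the tertiary carbon, and the racemic CHBr centre is deleted in step 3.

**Step 2**
Reactants: 2 bromohydrin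
Product: 3 (2E,6E)-10,11-epoxyfarnesol (racemic)
Conditions: K2CO3, MeOH, rt
Reagents that add atoms: none
Why: Intramolecular Williamson-type closure of the bromohydrin gives the epoxide, while carbonate-catalysed transesterification frees the allylic alcohol needed in step 4.

**Step 3**
Reactants: 3 epoxyfarnesol
Product: 5 (2E,6E)-3,7-dimethyldeca-2,6-diene-1,10-diol, via hydroxy aldehyde 4 (not isolated)
Conditions: H5IO6, THF–H2O, 0 °C; then NaBH4, MeOH, 0 °C
Reagents that add atoms: none
Why: Periodic acid hydrolyses the trisubstituted epoxide and cleaves the glycol (Malaprade cleavage) with loss of acetone, and borohydride reduction of the crude aldehyde parks C11 as a primary alcohol that tolerates steps 4 to 8.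

**Step 4**
Reactants: 5 diol
Product: 6 (2E,6E)-10-hydroxy-3,7-dimethyldeca-2,6-dienal
Conditions: MnO2, CH2Cl2, rt
Reagents that add atoms: none
Why: MnO2 oxidises only the allylic alcohol, so the saturated C11 carbinol needs no protecting group and the E geometry of C3=C4 is kept.

**Step 5**
Reactants: 6 hydroxy enal
Product: 7 (4E,8E)-4,8-dimethylundeca-4,8-dien-10-yn-1-ol
Conditions: TMSCHN2, LDA, THF, −78 °C → rt
Reagents that add atoms: (trimethylsilyl)diazomethane C[Si](C)(C)C=[N+]=[N-]
Why: Colvin rearrangement: addition of lithiated TMS-diazomethane to the enal, Peterson-type loss of silanolate and 1,2-hydride shift of the alkylidene carbene give the terminal enyne and bring in C1, without the methanol conjugate addition that enals suffer under carbonate/methanol homologation conditions.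

**Step 6**
Reactants: 8 2-butyn-1-ol
Product: 10 (Z)-3-iodobut-2-en-1-ol, via cyclic alkenylalanate 9 (not isolated)
Conditions: Red-Al, THF, 0 °C → rt; then I2, −78 → 0 °C
Reagents that add atoms: iodine II
Why: Hydroxyl-directed trans-hydroalumination of the propargylic alcohol places aluminium on the distal alkyne carbon in a five-membered alkoxyalanate, and iodinolysis with retention fixes iodine cis to CH2OH, which becomes the 12Z geometry (C11 cis to C14).

**Step 7**
Reactants: 10 (Z)-3-iodobut-2-en-1-ol
Product: 11 (Z)-1-bromo-3-iodobut-2-ene
Conditions: CBr4, PPh3, CH2Cl2, 0 °C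
Reagents that add atoms: carbon tetrabromide BrC(Br)(Br)Br
Why: Appel bromination of the primary allylic alcohol proceeds by SN2 at carbon without touching the vinyl iodide or the alkene geometry.

**Step 8**
Reactants: 7 hydroxy enyne; 11 (Z)-1-bromo-3-iodobut-2-ene
Product: 13 (4E,8E,10E,13Z)-14-iodo-4,8-dimethylpentadeca-4,8,10,13-tetraen-1-ol, via dienylzirconocene alkoxide 12 (not isolated)
Conditions: Cp2Zr(H)Cl (2.2 equiv), THF, rt; then 11, CuCl (15 mol %), 0 °C → rt
Reagents that add atoms: none
Why: The first equivalent of Schwartz reagent is consumed by the hydroxyl group, the second adds syn and terminally to the alkyne (hydrozirconation) to give the (1E,3E)-dienylzirconocene, and copper-catalysed SN2 allylation by the primary bromide forms C1–C14 with retention of all alkene geometries, because the iodine- and methyl-bearing γ-carbon blocks SN2′.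

**Step 9**
Reactants: 13 iodo tetraenol
Product: 14 (4E,8E,10E,13Z)-14-iodo-4,8-dimethylpentadeca-4,8,10,13-tetraenal
Conditions: Dess–Martin periodinane, CH2Cl2, 0 °C → rt
Reagents that add atoms: none
Why: Dess–Martin oxidation converts the primary alcohol into the aldehyde under mild conditions that leave the diene, the skipped CH2 and the vinyl iodide untouched.

**Step 10**
Reactants: 14 iodo tetraenal
Product: 15 (2Z,5E,7E,11E)-2,8,12-trimethylcyclotetradeca-2,5,7,11-tetraen-1-ol (racemic; the carbinol carbon is C11)
Conditions: CrCl2 (8 equiv), NiCl2 (2 mol %), DMF–THF, 3 mM, rt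
Reagents that add atoms: none
Why: Nozaki–Hiyama–Kishi macrocyclisation: the trisubstituted vinyl iodide is converted with retention of the Z geometry into the alkenylchromium(III), whose chemoselective addition to the aldehyde at high dilution closes the 14-membered ring, and the uncontrolled C11 carbinol is corrected in steps 11 and 12.

**Step 11**
Reactants: 15 macrocyclic alcohol
Product: 16 (2Z,5E,7E,11E)-2,8,12-trimethylcyclotetradeca-2,5,7,11-tetraen-1-one
Conditions: Dess–Martin periodinane, CH2Cl2, 0 °C
Reagents that add atoms: none
Why: Dess–Martin oxidation erases the uncontrolled centre without base, so the Z-enone and its doubly allylic C14 methylene should not isomerise.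

**Step 12**
Reactants: 16 macrocyclic Z-enone
Product: 17 (1S,2Z,5E,7E,11E)-2,8,12-trimethylcyclotetradeca-2,5,7,11-tetraen-1-ol (11S in cembrane numbering)
Conditions: (R)-Me-CBS (20 mol %), catecholborane, toluene, −78 °C
Reagents that add atoms: none
Why: Corey–Bakshi–Shibata reduction: the α-methylalkenyl residue (C12) acts as the large group and the C10 methylene chain as the small group, so the (R)-oxazaborolidine should deliver hydride to give the (11S)-alcohol, and catecholborane at −78 °C does not hydroborate the diene.

**Step 13**
Reactants: 17 (11S)-macrocyclic dienol; 18 2-bromoacrylic acid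
Product: 20 (1S,2S,11S)-11-hydroxycembra-3E,7E,12Z,15(17)-tetraen-16,2-olide, via silver 2-bromoacrylate 19 (not isolated)
Conditions: 18, Ag2CO3 (0.55 equiv per 18), THF, rt; then 17, Pd2(dba)3·CHCl3 (5 mol %), (R)-SEGPHOS (11 mol %), 45 °C, slow addition of 19
Reagents that add atoms: none
Why: Proposed new method: oxidative addition of Pd(0) into the C–Br bond of 19 and loss of AgBr give a cationic α-carboxyvinyl–Pd(II)(bisphosphine) that inserts syn into the disubstituted C1=C2 end of the s-trans diene (C15 to C1, Pd to C2), the resulting syn,syn-η3-allyl spans C2–C3–C4, and the pendant carboxylate attacks C2 from the face opposite to Pd and releases Pd(0). The closest known reaction types are the Larock heteroannulation of 1,3-dienes with o-halobenzoic acids, phenols and anilines and the cationic asymmetric Heck reaction; new are the α-haloacrylic acid partner in an enantioface-selective version and the macrocyclic 1,4,4-trisubstituted diene. The lactone closes 5-exo at the allyl terminus C2, because the seven-membered alternative at the fully substituted C4 is slower. C1 is set by the ligand-controlled choice of the Re face of C1 in the insertion, C2 follows from C1 because syn insertion plus anti attack is a net anti addition to an E-alkene and therefore gives the cis-fused (1S,2S) lactone, and the remote C11 carbinol should have little influence. The C3=C4 bond re-forms as E because C5 stays syn on the allyl unit. Chemoselectivity comes from the substrate, since only the diene offers a disubstituted alkene whose insertion gives a stabilised η3-allyl, the isolated trisubstituted C7=C8 and C12=C13 bonds do not insert, and the filled coordination sphere of the bisphosphine allyl cation blocks inner-sphere C–O formation.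

**Step 14**
Reactants: 20 hydroxy lactone
Product: 21 (1S,2S,7S,8S,11S)-7,8-epoxy-11-hydroxycembra-3E,12Z,15(17)-trien-16,2-olide
Conditions: ent-Shi ketone (from L-fructose, 30 mol %), Oxone, K2CO3, Bu4NHSO4, MeCN–DMM–aq. Na2B4O7/EDTA (pH ≈ 9.5), −5 °C
Reagents that add atoms: potassium peroxymonosulfate (Oxone) [K+].[O-]S(=O)(=O)OO
Why: Shi epoxidation: the chiral dioxirane attacks E-trisubstituted alkenes through a spiro transition state and the L-series ketone gives the (S,S)-epoxide, while C3=C4 is deactivated by the allylic lactone oxygen, C12=C13 by the allylic hydroxyl and its branching, and the methylene lactone is too electron-poor to react.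

**Step 15**
Reactants: 21 epoxy alcohol
Product: 22 (1S,2S,7S,8S,11R)-11-chloro-7,8-epoxycembra-3E,12Z,15(17)-trien-16,2-olide
Conditions: (Cl3C)2CO, PPh3, CH2Cl2, −20 °C
Reagents that add atoms: hexachloroacetone ClC(Cl)(Cl)C(=O)C(Cl)(Cl)Cl
Why: Appel-type chlorination with hexachloroacetone/PPh3 collapses the alkoxyphosphonium chloride ion pair by fast SN2, which is known to convert secondary allylic alcohols into unrearranged chlorides with inversion (11S → 11R) under neutral conditions that spare the epoxide.

**Step 16**
Reactants: 22 epoxy chloride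
Product: 23 (1S,2S,7S,8R,11R)-11-chloro-8-hydroperoxy-7-hydroxycembra-3E,12Z,15(17)-trien-16,2-olide
Conditions: anhydrous H2O2 in Et2O, H3PMo12O40 (2 mol %), 0 °C → rt
Reagents that add atoms: hydrogen peroxide OO
Why: Phosphomolybdic acid-catalysed perhydrolysis of epoxides: H2O2 opens the oxirane at the tertiary C8 with inversion (8S → 8R) and leaves the C7–O bond (7S) untouched, and the low-polarity ether medium keeps the allylic chloride from ionising.

**Step 17**
Reactants: 23 chloro hydroperoxide
Product: 24 7-O-deacetyldenticulatolide (1S,2S,7S,8R,11S)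
Conditions: Cs2CO3, DMF, 2 mM, 0 °C
Reagents that add atoms: none
Why: Intramolecular alkylation of a hydroperoxide: the OOH group is far more acidic and, as an α-nucleophile, more reactive than the C7 hydroxyl, and its anion displaces chloride 6-exo-tet with inversion (11R → 11S), which closes the cis-bridged 1,2-dioxane.

**Step 18**
Reactants: 24 7-O-deacetyldenticulatolide
Product: 25 denticulatolide
Conditions: Ac2O, pyridine, DMAP (cat.), CH2Cl2, 0 °C
Reagents that add atoms: acetic anhydride CC(=O)OC(C)=O
Why: Standard acylation of the only free (secondary) hydroxyl with retention at C7, under a weak amine base and low temperature that should not trigger Kornblum–DeLaMare cleavage at C11–H.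

**Compound list**
1 | (2E,6E)-farnesyl acetate | CC(=O)OC/C=C(\C)CC/C=C(\C)CCC=C(C)C | starting material
2 | 10-bromo-11-hydroxy-10,11-dihydrofarnesyl acetate | CC(=O)OC/C=C(\C)CC/C=C(\C)CCC(Br)C(C)(C)O | intermediate
3 | (2E,6E)-10,11-epoxyfarnesol | OC/C=C(\C)CC/C=C(\C)CCC1OC1(C)C | intermediate
4 | (4E,8E)-10-hydroxy-4,8-dimethyldeca-4,8-dienal | OC/C=C(\C)CC/C=C(\C)CCC=O | intermediate
5 | (2E,6E)-3,7-dimethyldeca-2,6-diene-1,10-diol | OC/C=C(\C)CC/C=C(\C)CCCO | intermediate
6 | (2E,6E)-10-hydroxy-3,7-dimethyldeca-2,6-dienal | O=C/C=C(\C)CC/C=C(\C)CCCO | intermediate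
7 | (4E,8E)-4,8-dimethylundeca-4,8-dien-10-yn-1-ol | C#C/C=C(\C)CC/C=C(\C)CCCO | intermediate
8 | 2-butyn-1-ol | CC#CCO | starting material
9 | sodium cyclic alkenyl(alkoxy)alanate | [Na+].CC1=CCO[Al-]1(OCCOC)OCCOC | intermediate
10 | (Z)-3-iodobut-2-en-1-ol | OC/C=C(\I)C | intermediate
11 | (Z)-1-bromo-3-iodobut-2-ene | BrC/C=C(\I)C | intermediate
12 | (1E,3E)-dienylzirconocene chloride, O-zirconocene alkoxide (Cp drawn σ-bonded) | Cl[Zr](C1C=CC=C1)(C1C=CC=C1)/C=C/C=C(\C)CC/C=C(\C)CCCO[Zr](Cl)(C1C=CC=C1)C1C=CC=C1 | intermediate
13 | (4E,8E,10E,13Z)-14-iodo-4,8-dimethylpentadeca-4,8,10,13-tetraen-1-ol | OCCC/C(C)=C/CC/C(C)=C/C=C/C/C=C(\I)C | intermediate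
14 | (4E,8E,10E,13Z)-14-iodo-4,8-dimethylpentadeca-4,8,10,13-tetraenal | O=CCC/C(C)=C/CC/C(C)=C/C=C/C/C=C(\I)C | intermediate
15 | (2Z,5E,7E,11E)-2,8,12-trimethylcyclotetradeca-2,5,7,11-tetraen-1-ol, racemic | C/C1=C/C/C=C/C=C(\C)CC/C=C(\C)CCC1O | intermediate
16 | (2Z,5E,7E,11E)-2,8,12-trimethylcyclotetradeca-2,5,7,11-tetraen-1-one | C/C1=C/C/C=C/C=C(\C)CC/C=C(\C)CCC1=O | intermediate
17 | (1S,2Z,5E,7E,11E)-2,8,12-trimethylcyclotetradeca-2,5,7,11-tetraen-1-ol | C/C1=C/C/C=C/C=C(\C)CC/C=C(\C)CC[C@@H]1O | intermediate
18 | 2-bromoacrylic acid | C=C(Br)C(=O)O | starting material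
19 | silver 2-bromoacrylate | [Ag+].C=C(Br)C([O-])=O | intermediate
20 | (1S,2S,11S)-11-hydroxycembra-3E,7E,12Z,15(17)-tetraen-16,2-olide | C=C1C(=O)O[C@H]2/C=C(\C)CC/C=C(\C)CC[C@H](O)/C(C)=C\C[C@@H]12 | intermediate
21 | (7S,8S)-7,8-epoxide of 20 | C=C1C(=O)O[C@H]2/C=C(\C)CC[C@@H]3O[C@@]3(C)CC[C@H](O)/C(C)=C\C[C@@H]12 | intermediate
22 | (11R)-11-chloro-(7S,8S)-7,8-epoxy lactone | C=C1C(=O)O[C@H]2/C=C(\C)CC[C@@H]3O[C@@]3(C)CC[C@@H](Cl)/C(C)=C\C[C@@H]12 | intermediate
23 | (7S,8R,11R)-11-chloro-8-hydroperoxy-7-hydroxy lactone | C=C1C(=O)O[C@H]2/C=C(\C)CC[C@H](O)[C@@](OO)(C)CC[C@@H](Cl)/C(C)=C\C[C@@H]12 | intermediate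
24 | 7-O-deacetyldenticulatolide | C=C1C(=O)O[C@H]2/C=C(\C)CC[C@H](O)[C@@]3(C)CC[C@H](OO3)/C(C)=C\C[C@@H]12 | intermediate
25 | denticulatolide | C=C1C(=O)O[C@H]2/C=C(\C)CC[C@H](OC(C)=O)[C@@]3(C)CC[C@H](OO3)/C(C)=C\C[C@@H]12 | target

**Totals:** 18 steps in all. The longest linear sequence is 16 steps (steps 1–5 and 8–18, from farnesyl acetate).

**Steps most likely to fail**

1. **Step 13 (key step).**
   - Risks: insertion into the internal, trisubstituted diene may be slow, so that self-coupling or polymerisation of the bromoacrylate takes over. β-Hydride loss from the allyl intermediate may compete with lactonisation. Facial selectivity may be poor. Partial inner-sphere C–O formation would erode the cis ring fusion.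
   - Fallback (known chemistry, from 17 back to 20): Mn(III)-based oxidative carbolactonisation of the diene with malonic acid (Mn(OAc)3·2H2O, AcOH, rt). The malonyl radical adds at C1, the allyl radical is oxidised, and a carboxyl group closes at C2 to give the α-carboxy lactone F1. Decarboxylative Mannich methylenation (aq. HCHO, Et2NH, NaOAc/AcOH) then gives 20. Stereocontrol is lost in this variant, so the isomers would have to be separated by chromatography.

2. **Step 17.**
   - Risks: ionisation of the allylic chloride with loss of configuration at C11, SN2′ attack, conjugate addition of the peroxy anion to the methylene lactone, or base-induced fragmentation of the β-hydroxy hydroperoxide.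
   - Fallback (from 22 back to 24): the order of the two C–O bond formations is reversed. Silver-assisted perhydrolysis of the chloride (AgOTf, anhydrous H2O2/Et2O, −40 °C) gives the C11 hydroperoxy epoxide F2. Its acid-catalysed 6-exo-tet opening of the oxirane at the tertiary C8 (cat. CSA, CH2Cl2) forms the dioxane without any base and without an external nucleophile at the epoxide.

3. **Step 14.**
   - Risks: mismatch between the facial preference of the dioxirane and the face of C7=C8 that the macrocycle exposes, competing oxidation at C12=C13, or cyclisation of the C11 hydroxyl onto the new epoxide.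
   - Fallback (from 20 back to 21): hydroxyl-directed catalytic asymmetric epoxidation, with the C11 carbinol as a bishomoallylic anchor for a Hf(IV)–chiral bishydroxamic acid complex and cumene hydroperoxide (toluene, 0 °C). The oxidant is then delivered intramolecularly to C7=C8 only. This fallback makes no new compound (F0).

**Further compounds**
F1 | step 13 | α-carboxy lactone (CO2H and H on C15 in place of the methylene group of 20) | O=C(O)C1C(=O)O[C@H]2/C=C(\C)CC/C=C(\C)CC[C@H](O)/C(C)=C\C[C@@H]12
F2 | step 17 | (11S)-11-hydroperoxy-(7S,8S)-7,8-epoxy lactone | C=C1C(=O)O[C@H]2/C=C(\C)CC[C@@H]3O[C@@]3(C)CC[C@H](OO)/C(C)=C\C[C@@H]12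
F0 | step 14 | none | none
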